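The target is traced back to a 10-epi-eudesmane: the C1–C5 bond is disconnected and C5–C10 reconnected, so the cyclopentane and cycloheptane rings become the decalin that (R)-carvone and ethyl vinyl ketone provide. One photochemical step exploits the C3 oxygen, the C4 methyl group, the β-hydrogen at C1 and the C10 carbon that bears the C14 methylene. It forms C1–C5, expands ring B to the seven-membered ring, copies the C10 configuration into C1 and leaves C10 as a carbinol. Its precursor is a santonin-like 6α-acetoxy-8α-silyloxy-10-epi-eudesma-1,4-dien-3-one whose C6, C7 and C8 already have the target configurations.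

Key step: step 11

Remark: eudesmane and guaiane numbering is used, α/β refer to the usual drawings (the C7 isopropyl group is β); the epimer mixtures at C2 of 3 and 7 and at C4 of 12 are carried on because these centres are erased in the following step (TBS = tert-butyldimethylsilyl).

Step 1
Reactants: 1 (R)-(−)-carvone
Product: 2 (R)-carvotanacetone
Conditions: H2 (1 atm), RhCl(PPh3)3 (cat.), toluene, rt
Reagents that add atoms: none
Why: Homogeneous hydrogenation with RhCl(PPh3)3 reduces the unhindered 1,1-disubstituted isopropenyl alkene and leaves the trisubstituted enone alkene, so the C5 stereocentre is carried over unchanged.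

Step 2
Reactants: 2 (R)-carvotanacetone
Product: 3 (2RS,5R)-2-methyl-5-(propan-2-yl)cyclohex-3-en-1-one
Conditions: KOtBu, tBuOH, rt; then cold 10% aq AcOH
Reagents that add atoms: none
Why: Base-mediated deconjugation, in which equilibrating base forms the extended dienolate by γ-deprotonation at C4 and kinetic protonation at the α-carbon should give the β,γ-unsaturated ketone without touching C5.

Step 3
Reactants: 3 (2RS,5R)-2-methyl-5-(propan-2-yl)cyclohex-3-en-1-one
Product: 5 (4R,5R)-4-hydroxy-2-methyl-5-(propan-2-yl)cyclohex-2-en-1-one, via trans-3,4-epoxy ketone 4 (not isolated)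
Conditions: mCPBA, CH2Cl2, 0 °C; then Et3N, rt
Reagents that add atoms: mCPBA, O=C(OO)c1cccc(Cl)c1
Why: Prilezhaev epoxidation of the isolated cis-alkene should occur mainly anti to the neighbouring isopropyl group, and E1cB opening of the β,γ-epoxy ketone then gives the γ-hydroxy enone with the hydroxyl trans to isopropyl (any cis isomer should be separable here).

Step 4
Reactants: 5 (4R,5R)-4-hydroxy-2-methyl-5-(propan-2-yl)cyclohex-2-en-1-one
Product: 6 (4R,5R)-4-(TBS-oxy)-2-methyl-5-(propan-2-yl)cyclohex-2-en-1-one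
Conditions: TBSCl, imidazole, DMF, rt
Reagents that add atoms: tert-butyldimethylsilyl chloride, CC(C)(C)[Si](C)(C)Cl
Why: Standard silylation of a secondary alcohol gives an ether that tolerates the basic annulation, the deconjugation and the photolysis medium and that keeps the C8 oxygen distinct from the later C6 oxygen.

Step 5
Reactants: 6 (4R,5R)-4-(TBS-oxy)-2-methyl-5-(propan-2-yl)cyclohex-2-en-1-one
Product: 7 (2RS,4S,5R)-4-(TBS-oxy)-2-methyl-5-(propan-2-yl)cyclohexan-1-one
Conditions: H2 (1 atm), Pd/C (10%), EtOAc, rt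
Reagents that add atoms: none
Why: Heterogeneous hydrogenation saturates the enone alkene, and the C2 epimer mixture is of no consequence because C2 is enolised in the annulation.

Step 6
Reactants: 7 (2RS,4S,5R)-4-(TBS-oxy)-2-methyl-5-(propan-2-yl)cyclohexan-1-one; 8 ethyl vinyl ketone
Product: 11 8α-(TBS-oxy)-10-epi-eudesm-4-en-3-one, via Michael adduct 9 (not isolated), via aldol ketol 10 (not isolated)
Conditions: KOH, EtOH, 0 °C to rt; then 70 °C
Reagents that add atoms: none
Why: Robinson annulation, in which the more substituted enolate adds to the enone by axial attack on the half-chair that holds the isopropyl and silyloxy groups equatorial, so the new C10–C1 bond is cis and the angular methyl trans to the C7 isopropyl group (10α-methyl), and aldol condensation closes ring A.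

Step 7
Reactants: 11 8α-(TBS-oxy)-10-epi-eudesm-4-en-3-one
Product: 12 8α-(TBS-oxy)-10-epi-eudesm-5-en-3-one (C4 epimers)
Conditions: KOtBu, tBuOH, rt; then cold 10% aq AcOH
Reagents that add atoms: none
Why: Base-mediated deconjugation of a 4-methyl-4-en-3-one, in which the extended dienolate formed by deprotonation at C6 is protonated kinetically at C4 and the double bond moves to C5–C6.

Step 8
Reactants: 12 8α-(TBS-oxy)-10-epi-eudesm-5-en-3-one (C4 epimers)
Product: 14 6α-hydroxy-8α-(TBS-oxy)-10-epi-eudesm-4-en-3-one, via 5α,6α-epoxide 13 (not isolated)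
Conditions: mCPBA, CH2Cl2, 0 °C; then Et3N, rt
Reagents that add atoms: mCPBA, O=C(OO)c1cccc(Cl)c1
Why: Prilezhaev epoxidation should take the α face because, with the C7 and C8 substituents equatorial, ring A is attached axially through C1 and covers the β face of C5–C6, and E1cB opening of the β,γ-epoxy ketone gives the 6α-alcohol trans to the C7 isopropyl group.

Step 9
Reactants: 14 6α-hydroxy-8α-(TBS-oxy)-10-epi-eudesm-4-en-3-one
Product: 15 6α-acetoxy-8α-(TBS-oxy)-10-epi-eudesm-4-en-3-one
Conditions: Ac2O, pyridine, 4-(dimethylamino)pyridine (cat.), CH2Cl2, rt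
Reagents that add atoms: acetic anhydride, CC(=O)OC(C)=O
Why: Nucleophile-catalysed acylation of the hindered allylic alcohol gives the γ-acetoxy enone, which protects C6–OH through the dehydrogenation, the photolysis and the later dehydration and mirrors the 6α-acyloxy pattern of santonin.

Step 10
Reactants: 15 6α-acetoxy-8α-(TBS-oxy)-10-epi-eudesm-4-en-3-one
Product: 16 6α-acetoxy-8α-(TBS-oxy)-10-epi-eudesma-1,4-dien-3-one
Conditions: DDQ, dioxane, reflux
Reagents that add atoms: none
Why: DDQ dehydrogenation of a 4-en-3-one in neutral dioxane proceeds through the kinetically formed 2,4-dienol and hydride abstraction from C1, which should give the cross-conjugated dienone with all stereocentres intact.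

Step 11
Reactants: 16 6α-acetoxy-8α-(TBS-oxy)-10-epi-eudesma-1,4-dien-3-one
Product: 17 6α-acetoxy-10β-hydroxy-8α-(TBS-oxy)-1βH-guai-4-en-3-one
Conditions: hν (high-pressure Hg lamp, Pyrex filter), AcOH/H2O (1:1), N2, 15–20 °C
Reagents that add atoms: water, O
Why: Excitation of the cross-conjugated dienone bonds the two β-carbons C1 and C5 to give a cyclopropyl oxyallyl zwitterion that acetic acid protonates on oxygen, water then attacks C10 from the side opposite the C5–C10 bond as that bond breaks, and the resulting dienol tautomerises to the 4-en-3-one. The closest known reaction is the santonin-type photorearrangement of 4-methyl cross-conjugated cyclohexadienones in aqueous acetic acid to 10-hydroxy hydroazulenones. The five-membered ring closes by C1–C5 (β,β) bonding of the excited dienone, formally a 3-exo closure to a bicyclo[3.1.0]hexane, and the seven-membered ring arises by one-carbon expansion of ring B when its C5–C10 bond, now a cyclopropane bond, is cleaved. C1 is controlled by C10, since the C6–C9 tether of ring B forces C6 and C9 to be cis on the cyclopropane so that C1–C5 bonding is possible on one face only (10α-methyl gives 1β-H), and C10 is set by backside attack of water (inversion, 10β-OH). The step needs the 5/7 product over spiro or lumiketone products, which the C4 methyl group (positive charge at C4 next to C5 directs C5–C10 cleavage) and the acidic aqueous medium secure, and the 6α-acyloxy group is tolerated as in santonin.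

Step 12
Reactants: 17 6α-acetoxy-10β-hydroxy-8α-(TBS-oxy)-1βH-guai-4-en-3-one
Product: 18 6α-acetoxy-8α-(TBS-oxy)-1βH-guai-4-ene-3β,10β-diol
Conditions: (R)-1-methyl-3,3-diphenyltetrahydro-1H,3H-pyrrolo[1,2-c][1,3,2]oxazaborole (0.3 equiv), BH3·SMe2, THF, −30 °C; then MeOH
Reagents that add atoms: none
Why: Corey–Bakshi–Shibata reduction, in which the (R)-catalyst treats the C4 alkene carbon as the large and C2 as the small substituent and delivers hydride to the α (Re) face of C3, so the 3β-alcohol (3S) should form under reagent control by 1,2-reduction.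

Step 13
Reactants: 18 6α-acetoxy-8α-(TBS-oxy)-1βH-guai-4-ene-3β,10β-diol
Product: 19 6α-acetoxy-3β,8α-bis(TBS-oxy)-1βH-guai-4-en-10β-ol
Conditions: TBSCl, imidazole, DMF, rt
Reagents that add atoms: tert-butyldimethylsilyl chloride, CC(C)(C)[Si](C)(C)Cl
Why: Silylation of the secondary allylic 3β-alcohol, for which the tertiary C10 alcohol is too hindered, stops the 3β-hydroxyl from directing the later epoxidation to the β face or from being oxidised.

Step 14
Reactants: 19 6α-acetoxy-3β,8α-bis(TBS-oxy)-1βH-guai-4-en-10β-ol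
Product: 20 6α-acetoxy-3β,8α-bis(TBS-oxy)-1βH-guaia-4,10(14)-diene
Conditions: SOCl2, pyridine, −20 °C to 0 °C
Reagents that add atoms: none
Why: Dehydration through the chlorosulfite by anti elimination in pyridine, in which the allylic C1 hydrogen is syn to the 10β leaving group and cannot take part, so proton loss from the freely rotating C14 methyl group should give the exocyclic alkene while this is still the only free hydroxyl in the molecule.

Step 15
Reactants: 20 6α-acetoxy-3β,8α-bis(TBS-oxy)-1βH-guaia-4,10(14)-diene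
Product: 21 3β,8α-bis(TBS-oxy)-1βH-guaia-4,10(14)-dien-6α-ol
Conditions: K2CO3, MeOH, rt
Reagents that add atoms: none
Why: Base-catalysed transesterification with methanol removes the allylic acetate and leaves the silyl ethers and both alkenes untouched.

Step 16
Reactants: 21 3β,8α-bis(TBS-oxy)-1βH-guaia-4,10(14)-dien-6α-ol
Product: 22 4α,5α-epoxy-3β,8α-bis(TBS-oxy)-1βH-guai-10(14)-en-6α-ol
Conditions: VO(acac)2 (cat.), tBuOOH, CH2Cl2, 0 °C to rt
Reagents that add atoms: tert-butyl hydroperoxide, CC(C)(C)OO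
Why: Hydroxyl-directed vanadium-catalysed epoxidation delivers oxygen to the tetrasubstituted C4–C5 alkene syn to the 6α-alcohol and anti to the 3β-silyloxy group, which sets the C4 oxygen α, and it leaves the exocyclic alkene alone because that alkene has no allylic hydroxyl.

Step 17
Reactants: 22 4α,5α-epoxy-3β,8α-bis(TBS-oxy)-1βH-guai-10(14)-en-6α-ol
Product: 23 4α,5α-epoxy-3β,8α-bis(TBS-oxy)-1βH-guai-10(14)-en-6-one
Conditions: Dess–Martin periodinane, pyridine, CH2Cl2, rt
Reagents that add atoms: none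
Why: Dess–Martin oxidation of the secondary epoxy alcohol under buffered conditions gives the α,β-epoxy ketone without epimerising C7 or opening the epoxide.

Step 18
Reactants: 23 4α,5α-epoxy-3β,8α-bis(TBS-oxy)-1βH-guai-10(14)-en-6-one
Product: 25 3β,8α-bis(TBS-oxy)-1βH-guaia-5,10(14)-dien-4α-ol, via epoxy hydrazone 24 (not isolated)
Conditions: N2H4·H2O, AcOH (cat.), MeOH, 0 °C to rt, argon
Reagents that add atoms: none
Why: Wharton transposition, in which the hydrazone opens the epoxide at C5 and loses dinitrogen, so the C6 carbonyl carbon becomes an alkene CH and the C4–O bond, never broken, keeps the 4α configuration in the tertiary allylic alcohol.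

Step 19
Reactants: 25 3β,8α-bis(TBS-oxy)-1βH-guaia-5,10(14)-dien-4α-ol
Product: 28 3β,8α-bis(TBS-oxy)-1βH,5αH-guai-10(14)-ene-4α,6α-diol, via dimethylsilyl ether 26 (not isolated), via cyclic siloxane 27 (not isolated)
Conditions: HMe2SiCl, Et3N, 4-(dimethylamino)pyridine (cat.), CH2Cl2, 0 °C to rt; then Pt2[(CH2=CHSiMe2)2O]3 (cat., zerovalent platinum), toluene, 60 °C; then 30% H2O2, KF, KHCO3, THF/MeOH, rt
Reagents that add atoms: hydrogen peroxide, OO
Why: Intramolecular hydrosilylation of an allylic alcohol followed by Tamao–Fleming oxidation, in which the Si–H tethered to the 4α oxygen adds syn across C5=C6 in the 5-endo mode on the α face (H to C5, Si to C6), the exocyclic alkene being out of reach of the tether, and oxidation with retention gives 5α-H and 6α-OH.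

Step 20
Reactants: 28 3β,8α-bis(TBS-oxy)-1βH,5αH-guai-10(14)-ene-4α,6α-diol
Product: 29 1βH,5αH-guai-10(14)-ene-3β,4α,6α,8α-tetraol
Conditions: Bu4NF, THF, rt to 40 °C
Reagents that add atoms: none
Why: Fluoride-mediated desilylation removes both secondary silyl ethers in one operation and leaves the alkene and the tertiary alcohol untouched.

Step 21
Reactants: 29 1βH,5αH-guai-10(14)-ene-3β,4α,6α,8α-tetraol
Product: 30 3β,6α,8α-triacetoxy-1βH,5αH-guai-10(14)-en-4α-ol (CNP0147943.1)
Conditions: Ac2O, pyridine, 4-(dimethylamino)pyridine (cat.), CH2Cl2, rt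
Reagents that add atoms: acetic anhydride, CC(=O)OC(C)=O
Why: Nucleophile-catalysed acetylation esterifies the three secondary alcohols at C3, C6 and C8, whereas the hindered tertiary C4 alcohol should not react at room temperature, which gives the target.

Compound list
1 | (R)-(−)-carvone, (5R)-2-methyl-5-(prop-1-en-2-yl)cyclohex-2-en-1-one | CC1=CC[C@H](CC1=O)C(C)=C | starting material
2 | (R)-carvotanacetone, (5R)-2-methyl-5-(propan-2-yl)cyclohex-2-en-1-one | CC1=CC[C@H](CC1=O)C(C)C | intermediate
3 | (2RS,5R)-2-methyl-5-(propan-2-yl)cyclohex-3-en-1-one (C2 epimers) | CC1C=C[C@H](CC1=O)C(C)C | intermediate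
4 | (2RS)-3,4-epoxy-2-methyl-5-(propan-2-yl)cyclohexan-1-one, oxirane trans to isopropyl | CC1[C@@H]2O[C@@H]2[C@H](CC1=O)C(C)C | intermediate (not isolated)
5 | (4R,5R)-4-hydroxy-2-methyl-5-(propan-2-yl)cyclohex-2-en-1-one, hydroxyl trans to isopropyl | CC1=C[C@H](O)[C@H](CC1=O)C(C)C | intermediate
6 | (4R,5R)-4-[(tert-butyldimethylsilyl)oxy]-2-methyl-5-(propan-2-yl)cyclohex-2-en-1-one | CC1=C[C@H](O[Si](C)(C)C(C)(C)C)[C@H](CC1=O)C(C)C | intermediate
7 | (2RS,4S,5R)-4-[(tert-butyldimethylsilyl)oxy]-2-methyl-5-(propan-2-yl)cyclohexan-1-one (C2 epimers) | CC1C[C@H](O[Si](C)(C)C(C)(C)C)[C@H](CC1=O)C(C)C | intermediate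
8 | ethyl vinyl ketone, pent-1-en-3-one | CCC(=O)C=C | starting material
9 | (2S,4S,5R)-4-[(tert-butyldimethylsilyl)oxy]-2-methyl-2-(3-oxopentyl)-5-(propan-2-yl)cyclohexan-1-one, oxopentyl chain cis to isopropyl | C[C@]1(CCC(=O)CC)C[C@H](O[Si](C)(C)C(C)(C)C)[C@H](CC1=O)C(C)C | intermediate (not isolated)
10 | 5α-hydroxy-8α-[(tert-butyldimethylsilyl)oxy]-10-epi-eudesman-3-one, cis-fused ketol (C4 epimers) | CC1[C@]2(O)C[C@H](C(C)C)[C@@H](O[Si](C)(C)C(C)(C)C)C[C@]2(C)CCC1=O | intermediate (not isolated)
11 | 8α-[(tert-butyldimethylsilyl)oxy]-10-epi-eudesm-4-en-3-one (7β-isopropyl, 10α-methyl) | CC1=C2C[C@H](C(C)C)[C@@H](O[Si](C)(C)C(C)(C)C)C[C@]2(C)CCC1=O | intermediate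
12 | 8α-[(tert-butyldimethylsilyl)oxy]-10-epi-eudesm-5-en-3-one (C4 epimers) | CC1C2=C[C@H](C(C)C)[C@@H](O[Si](C)(C)C(C)(C)C)C[C@]2(C)CCC1=O | intermediate
13 | 5α,6α-epoxy-8α-[(tert-butyldimethylsilyl)oxy]-10-epi-eudesman-3-one (C4 epimers) | CC1[C@@]23O[C@H]3[C@H](C(C)C)[C@@H](O[Si](C)(C)C(C)(C)C)C[C@]2(C)CCC1=O | intermediate (not isolated)
14 | 6α-hydroxy-8α-[(tert-butyldimethylsilyl)oxy]-10-epi-eudesm-4-en-3-one | CC1=C2[C@@H](O)[C@H](C(C)C)[C@@H](O[Si](C)(C)C(C)(C)C)C[C@]2(C)CCC1=O | intermediate
15 | 6α-acetoxy-8α-[(tert-butyldimethylsilyl)oxy]-10-epi-eudesm-4-en-3-one | CC1=C2[C@@H](OC(C)=O)[C@H](C(C)C)[C@@H](O[Si](C)(C)C(C)(C)C)C[C@]2(C)CCC1=O | intermediate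
16 | 6α-acetoxy-8α-[(tert-butyldimethylsilyl)oxy]-10-epi-eudesma-1,4-dien-3-one (7β-isopropyl, 10α-methyl), precursor of the key step | CC1=C2[C@@H](OC(C)=O)[C@H](C(C)C)[C@@H](O[Si](C)(C)C(C)(C)C)C[C@]2(C)C=CC1=O | intermediate
17 | 6α-acetoxy-10β-hydroxy-8α-[(tert-butyldimethylsilyl)oxy]-1βH-guai-4-en-3-one (7β-isopropyl, 10α-methyl), product of the key step | C[C@]1(O)C[C@H](O[Si](C)(C)C(C)(C)C)[C@@H](C(C)C)[C@H](OC(C)=O)C2=C(C)C(=O)C[C@H]12 | intermediate
18 | 6α-acetoxy-8α-[(tert-butyldimethylsilyl)oxy]-1βH-guai-4-ene-3β,10β-diol | C[C@]1(O)C[C@H](O[Si](C)(C)C(C)(C)C)[C@@H](C(C)C)[C@H](OC(C)=O)C2=C(C)[C@@H](O)C[C@H]12 | intermediate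
19 | 6α-acetoxy-3β,8α-bis[(tert-butyldimethylsilyl)oxy]-1βH-guai-4-en-10β-ol | C[C@]1(O)C[C@H](O[Si](C)(C)C(C)(C)C)[C@@H](C(C)C)[C@H](OC(C)=O)C2=C(C)[C@@H](O[Si](C)(C)C(C)(C)C)C[C@H]12 | intermediate
20 | 6α-acetoxy-3β,8α-bis[(tert-butyldimethylsilyl)oxy]-1βH-guaia-4,10(14)-diene | C=C1C[C@H](O[Si](C)(C)C(C)(C)C)[C@@H](C(C)C)[C@H](OC(C)=O)C2=C(C)[C@@H](O[Si](C)(C)C(C)(C)C)C[C@H]12 | intermediate
21 | 3β,8α-bis[(tert-butyldimethylsilyl)oxy]-1βH-guaia-4,10(14)-dien-6α-ol | C=C1C[C@H](O[Si](C)(C)C(C)(C)C)[C@@H](C(C)C)[C@H](O)C2=C(C)[C@@H](O[Si](C)(C)C(C)(C)C)C[C@H]12 | intermediate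
22 | 4α,5α-epoxy-3β,8α-bis[(tert-butyldimethylsilyl)oxy]-1βH-guai-10(14)-en-6α-ol | C=C1C[C@H](O[Si](C)(C)C(C)(C)C)[C@@H](C(C)C)[C@H](O)[C@]23O[C@]3(C)[C@@H](O[Si](C)(C)C(C)(C)C)C[C@H]12 | intermediate
23 | 4α,5α-epoxy-3β,8α-bis[(tert-butyldimethylsilyl)oxy]-1βH-guai-10(14)-en-6-one | C=C1C[C@H](O[Si](C)(C)C(C)(C)C)[C@@H](C(C)C)C(=O)[C@]23O[C@]3(C)[C@@H](O[Si](C)(C)C(C)(C)C)C[C@H]12 | intermediate
24 | hydrazone of 23 at C6 | C=C1C[C@H](O[Si](C)(C)C(C)(C)C)[C@@H](C(C)C)C(=NN)[C@]23O[C@]3(C)[C@@H](O[Si](C)(C)C(C)(C)C)C[C@H]12 | intermediate (not isolated)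
25 | 3β,8α-bis[(tert-butyldimethylsilyl)oxy]-1βH-guaia-5,10(14)-dien-4α-ol | C=C1C[C@H](O[Si](C)(C)C(C)(C)C)[C@@H](C(C)C)C=C2[C@](C)(O)[C@@H](O[Si](C)(C)C(C)(C)C)C[C@H]12 | intermediate
26 | 4α-O-dimethylsilyl ether of 25 | C=C1C[C@H](O[Si](C)(C)C(C)(C)C)[C@@H](C(C)C)C=C2[C@](C)(O[SiH](C)C)[C@@H](O[Si](C)(C)C(C)(C)C)C[C@H]12 | intermediate (not isolated)
27 | cyclic siloxane with the 4α-O–SiMe2–C6α bridge (1βH, 5αH) | C=C1C[C@H](O[Si](C)(C)C(C)(C)C)[C@@H](C(C)C)[C@H]3[C@H]2[C@](C)(O[Si]3(C)C)[C@@H](O[Si](C)(C)C(C)(C)C)C[C@H]12 | intermediate (not isolated)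
28 | 3β,8α-bis[(tert-butyldimethylsilyl)oxy]-1βH,5αH-guai-10(14)-ene-4α,6α-diol | C=C1C[C@H](O[Si](C)(C)C(C)(C)C)[C@@H](C(C)C)[C@H](O)[C@H]2[C@](C)(O)[C@@H](O[Si](C)(C)C(C)(C)C)C[C@H]12 | intermediate
29 | 1βH,5αH-guai-10(14)-ene-3β,4α,6α,8α-tetraol | C=C1C[C@H](O)[C@@H](C(C)C)[C@H](O)[C@@H]2[C@@H]1C[C@H](O)[C@@]2(C)O | intermediate
30 | 3β,6α,8α-triacetoxy-1βH,5αH-guai-10(14)-en-4α-ol (CNP0147943.1) | C=C1C[C@H](OC(C)=O)[C@@H](C(C)C)[C@H](OC(C)=O)[C@@H]2[C@@H]1C[C@H](OC(C)=O)[C@@]2(C)O | target

Total step count: 21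
Longest linear sequence: 21 steps (1 to 30)

Steps most likely to fail

Step 14 (dehydration at C10). What may go wrong is loss of regiocontrol in the elimination: proton loss from C9 instead of C14, or ionisation followed by hydride shift from the allylic C1. The fallback sets out from 19: the same elimination is accepted even if it delivers mainly the endocyclic 6α-acetoxy-3β,8α-bis(TBS-oxy)-1βH-guaia-4,9-diene F1. F1 is then irradiated with xylene as triplet sensitiser in a hindered alcohol. Photoprotonation of the twisted cycloheptene and loss of a C14 proton move the double bond against the thermodynamic bias to the exocyclic position, while the tetrasubstituted cyclopentene cannot twist and stays inert. The fallback rejoins the route at 20.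

Step 18 (Wharton transposition). What may go wrong is slow hydrazone formation at the hindered ketone between the quaternary C5 and the isopropyl-bearing C7, with epoxide opening by hydrazine or over-reduction competing. The fallback sets out from epoxy alcohol 22: 1,1'-thiocarbonyldiimidazole converts the 6α-alcohol into the 6α-O-(imidazol-1-ylthiocarbonyl) derivative F2. Bu3SnH with 2,2'-azobis(2-methylpropionitrile) in toluene at 80 °C then generates the C6 radical, which opens the adjacent epoxide at C5–O and gives, after hydrogen transfer to the C4 alkoxy radical, the 4α-hydroxy-5-ene. The fallback rejoins the route at 25.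

Step 19 (tethered hydrosilylation and oxidation). What may go wrong is failure of the 5-endo hydrosilylation at the trisubstituted alkene, or platinum-induced migration or hydrosilylation of the exocyclic alkene. The fallback sets out from epoxy ketone 23 and bypasses 25: SmI2 in THF/MeOH at −78 °C cleaves the C5–O bond next to the carbonyl and gives the β-hydroxy ketone 4α-hydroxy-3β,8α-bis(TBS-oxy)-1βH,5αH-guai-10(14)-en-6-one F3. C5 is protonated from the face of the samarium-bound C4 alkoxide and can be equilibrated with mild base if needed. Narasaka–Prasad reduction (Et2BOMe, NaBH4, THF/MeOH, −78 °C) then gives the syn-1,3-diol with 6α-OH. The fallback rejoins the route at 28.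

Further compounds
F1 | step 14 | 6α-acetoxy-3β,8α-bis[(tert-butyldimethylsilyl)oxy]-1βH-guaia-4,9-diene | CC1=C[C@H](O[Si](C)(C)C(C)(C)C)[C@@H](C(C)C)[C@H](OC(C)=O)C2=C(C)[C@@H](O[Si](C)(C)C(C)(C)C)C[C@H]12
F2 | step 18 | 4α,5α-epoxy-6α-[(1H-imidazol-1-ylcarbonothioyl)oxy]-3β,8α-bis[(tert-butyldimethylsilyl)oxy]-1βH-guai-10(14)-ene | C=C1C[C@H](O[Si](C)(C)C(C)(C)C)[C@@H](C(C)C)[C@H](OC(=S)n4ccnc4)[C@]23O[C@]3(C)[C@@H](O[Si](C)(C)C(C)(C)C)C[C@H]12
F3 | step 19 | 4α-hydroxy-3β,8α-bis[(tert-butyldimethylsilyl)oxy]-1βH,5αH-guai-10(14)-en-6-one | C=C1C[C@H](O[Si](C)(C)C(C)(C)C)[C@@H](C(C)C)C(=O)[C@H]2[C@](C)(O)[C@@H](O[Si](C)(C)C(C)(C)C)C[C@H]12
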